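**Retrosynthetic overview**
1. Target 18 ⇐ diol lactone 16: the two side-chain esters go on last (primary acetate, then secondary angelate).
2. 16 ⇐ acyclic bromo dienoate 12: the C7–C8 bond is made by an intramolecular indium allylation in which the acrylate β-carbon (normally an acceptor) attacks the aldehyde carbon. This one step closes the seven-membered carbocycle first and the cis α-methylene-γ-lactone second, and sets C7 and C8.
3. 12 ⇐ δ-lactone 8 (half-reduction, vinylalumination, SN2' bromination); the δ-lactone is a temporary ring that fixes the Z C5=C6 alkene.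
4. 8 ⇐ β-hydroxy ketone 6 (ketene ylide) ⇐ enone 3 + MeMgBr + aldehyde 4 (one-pot asymmetric conjugate addition–aldol sets C10, C1, C2) ⇐ cross-metathesis of 1 and 2.

Atom labels (sesquiterpene-lactone numbering): C8 = lactone CH–O, C7 = ring-fusion CH, C11/C13 = lactone α-carbon and exocyclic CH2, C5=C6 = ring alkene, C1 = ring CH bearing the side chain, C2 = side-chain CH–O, C10 = ring CH–CH3.

Assumption: the ferrocenyl diphosphine enantiomer named in step 2 is taken to deliver methyl to the Re face of C4 of enone 3; if the sense is opposite, its mirror image is used and nothing else changes.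

**Step 1**
Reactants: 1 but-3-en-2-one; 2 4,4-diethoxybut-1-ene
Product: 3 (3E)-6,6-diethoxyhex-3-en-2-one
Conditions: 1 (3 equiv), second-generation Grubbs catalyst (2 mol%), CH2Cl2, 40 °C
Reagents that add atoms: none
Why: Olefin cross-metathesis of a terminal alkene with an electron-poor enone favours the cross product and gives the E enone under thermodynamic control; no stereocentre is formed.

**Step 2**
Reactants: 3 (3E)-6,6-diethoxyhex-3-en-2-one; 4 3-{[tert-butyl(dimethyl)silyl]oxy}propanal
Product: 6 (3R,4R)-3-[(1S)-3-{[tert-butyl(dimethyl)silyl]oxy}-1-hydroxypropyl]-6,6-diethoxy-4-methylhexan-2-one, via magnesium enolate 5 (not isolated)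
Conditions: MeMgBr (1.2 equiv), CuBr·SMe2 (5 mol%), (R)-1-[(S)-2-(diphenylphosphino)ferrocenyl]ethyldicyclohexylphosphine (6 mol%), t-BuOMe, −75 °C; then 4 (1.5 equiv), −75 °C; aq NH4Cl
Reagents that add atoms: methylmagnesium bromide, C[Mg]Br
Why: Ligand-controlled copper-catalysed asymmetric conjugate addition sets C10 (R) and leaves a regiodefined (Z)-magnesium enolate that adds to 4 through a chair Zimmerman–Traxler transition state (syn aldol, C1/C2), the aldehyde approaching the enolate face opposite the CH2CH(OEt)2 arm of the A(1,3)-minimised C10 centre; minor diastereomers are removed on Et3N-buffered silica.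

**Step 3**
Reactants: 6 (the β-hydroxy ketone)
Product: 8 (5S,6S)-5-[(2R)-4,4-diethoxybutan-2-yl]-6-(2-{[tert-butyl(dimethyl)silyl]oxy}ethyl)-4-methyl-5,6-dihydro-2H-pyran-2-one, via phosphorane ester 7 (not isolated)
Conditions: Ph3P=C=C=O (1.3 equiv), toluene, 80 °C
Reagents that add atoms: (triphenylphosphoranylidene)ketene, O=C=C=P(c1ccccc1)(c1ccccc1)c1ccccc1
Why: The secondary alcohol adds to the ketene ylide (Bestmann reagent) and the resulting stabilised phosphorane closes by intramolecular Wittig olefination on the methyl ketone, so the six-membered lactone locks the new C5=C6 alkene as Z (C1 cis to C7) without touching the three stereocentres.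

**Step 4**
Reactants: 8 (the δ-lactone)
Product: 10 methyl (3RS,4Z,6S,7R)-6-[(1S)-3-{[tert-butyl(dimethyl)silyl]oxy}-1-hydroxypropyl]-9,9-diethoxy-3-hydroxy-5,7-dimethyl-2-methylidenenon-4-enoate, via lactol 9 (not isolated)
Conditions: iBu2AlH (1.05 equiv), CH2Cl2, −78 °C; then CH2=C(CO2Me)Al(iBu)2 (3 equiv; from methyl propiolate, iBu2AlH, NMO, THF, 0 °C), −78 → 23 °C; aq potassium sodium tartrate
Reagents that add atoms: methyl propiolate, C#CC(=O)OC
Why: Half-reduction gives an aluminium lactolate that opens to the (Z)-enal on warming and is trapped by 1,2-addition of the α-aluminoacrylate (vinylalumination, a Baylis–Hillman equivalent that needs no nucleophilic amine, so the Z alkene is not isomerised); the new carbinol forms as an epimer mixture that is erased in step 5.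

**Step 5**
Reactants: 10 (the diol)
Product: 12 methyl (2Z,4Z)-2-(bromomethyl)-5-[(2S,3S,4R,6RS)-2-(2-{[tert-butyl(dimethyl)silyl]oxy}ethyl)-6-ethoxy-4-methyloxan-3-yl]hexa-2,4-dienoate, via cyclic acetal 11 (not isolated)
Conditions: PPTS (10 mol%), CH2Cl2, 23 °C; then NBS (2 equiv), Me2S (2.4 equiv), −20 → 0 °C
Reagents that add atoms: N-bromosuccinimide, O=C1CCC(=O)N1Br
Why: Acid-catalysed transacetalisation ties the C2 hydroxyl and the C8 acetal into a six-membered cyclic acetal so that the hydroxyl cannot attack the activated allylic system, after which the Corey–Kim reagent converts only the doubly allylic alcohol into the rearranged primary bromide by SN2' attack of bromide, giving the conjugated (2Z,4Z)-dienoate.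

**Step 6**
Reactants: 12 (the allylic bromide)
Product: 16 (3aR,6S,7R,8aR)-6-[(1S)-1,3-dihydroxypropyl]-5,7-dimethyl-3-methylidene-3,3a,6,7,8,8a-hexahydro-2H-cyclohepta[b]furan-2-one, via bromo lactol 13 (not isolated), via allylindium 14 (not isolated), via hydroxy ester 15 (not isolated)
Conditions: 1 M HCl, THF, 23 °C; then sat. aq NH4Cl, In powder (2 equiv), THF/H2O (0.005 M), 23 °C; 1 M HCl work-up
Reagents that add atoms: water, O
Why: Hydrolysis frees the C8 aldehyde (as its lactol) and the primary alcohol, and indium insertion gives a 2-(methoxycarbonyl)allyl indium reagent in which the acrylate β-carbon C7 is a polarity-reversed, homoenolate-type donor that attacks the aldehyde carbon C8 in an intramolecular Barbier allylation through a closed chair transition state at the γ-carbon (C7, not the distal C5), closing the cycloheptene and then the lactone; the (Z)-allyl unit places C6 axial and C9 equatorial, which gives the cis ring fusion (7R,8R), and the tether adopts the cycloheptene chair with the C10 methyl and the C1 side chain both pseudo-equatorial (the alternative puts the methyl syn-axial to the indium-bound oxygen), which places the lactone cis to the C1 side chain.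

**Step 7**
Reactants: 16 (the diol lactone)
Product: 17 (3S)-3-[(3aR,6S,7R,8aR)-5,7-dimethyl-3-methylidene-2-oxo-3,3a,6,7,8,8a-hexahydro-2H-cyclohepta[b]furan-6-yl]-3-hydroxypropyl acetate
Conditions: AcCl (1.1 equiv), 2,4,6-collidine, CH2Cl2, −78 °C
Reagents that add atoms: acetyl chloride, CC(=O)Cl
Why: Kinetic chemoselective esterification: with the hindered base at low temperature the primary hydroxyl is acetylated much faster than the secondary C2 hydroxyl next to the ring, and no stereocentre is touched.

**Step 8**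
Reactants: 17 (the monoacetate)
Product: 18 (3aR,6S,7R,8aR)-6-[(1S)-3-acetoxy-1-{[(2Z)-2-methylbut-2-enoyl]oxy}propyl]-5,7-dimethyl-3-methylidene-3,3a,6,7,8,8a-hexahydro-2H-cyclohepta[b]furan-2-one (target)
Conditions: angelic acid (3 equiv), 2,4,6-trichlorobenzoyl chloride (3 equiv), Et3N, toluene, 23 °C; then 17, 80 °C
Reagents that add atoms: angelic acid [(2Z)-2-methylbut-2-enoic acid], C/C=C(/C)C(=O)O
Why: Yamaguchi-type esterification through the preformed mixed anhydride, run without DMAP, acylates the hindered secondary alcohol with retention at C2 and avoids nucleophile-induced isomerisation of the angelate to the tiglate and conjugate addition to the α-methylene lactone.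

**Compound list**
1 | but-3-en-2-one (methyl vinyl ketone) | CC(=O)C=C | starting material
2 | 4,4-diethoxybut-1-ene (but-3-enal diethyl acetal) | C=CCC(OCC)OCC | starting material
3 | (3E)-6,6-diethoxyhex-3-en-2-one | CC(=O)/C=C/CC(OCC)OCC | intermediate
4 | 3-{[tert-butyl(dimethyl)silyl]oxy}propanal | O=CCCO[Si](C)(C)C(C)(C)C | starting material
5 | bromomagnesium (Z)-enolate (C2=C3) of (4R)-6,6-diethoxy-4-methylhexan-2-one, formed in the flask | CCOC(OCC)C[C@@H](C)/C=C(/C)O[Mg]Br | intermediate
6 | (3R,4R)-3-[(1S)-3-{[tert-butyl(dimethyl)silyl]oxy}-1-hydroxypropyl]-6,6-diethoxy-4-methylhexan-2-one | CCOC(OCC)C[C@@H](C)[C@H]([C@H](CCO[Si](C)(C)C(C)(C)C)O)C(C)=O | intermediate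
7 | (triphenylphosphoranylidene)acetate ester of 6 at the secondary hydroxyl, formed in the flask | CCOC(OCC)C[C@@H](C)[C@H]([C@H](CCO[Si](C)(C)C(C)(C)C)OC(=O)C=P(c1ccccc1)(c1ccccc1)c1ccccc1)C(C)=O | intermediate
8 | (5S,6S)-5-[(2R)-4,4-diethoxybutan-2-yl]-6-(2-{[tert-butyl(dimethyl)silyl]oxy}ethyl)-4-methyl-5,6-dihydro-2H-pyran-2-one | CCOC(OCC)C[C@@H](C)[C@@H]1[C@H](CCO[Si](C)(C)C(C)(C)C)OC(=O)C=C1C | intermediate
9 | lactol of 8 (2-hydroxy-5,6-dihydro-2H-pyran, both anomers), present as its diisobutylaluminium alkoxide | CCOC(OCC)C[C@@H](C)[C@@H]1[C@H](CCO[Si](C)(C)C(C)(C)C)OC(O)C=C1C | intermediate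
10 | methyl (3RS,4Z,6S,7R)-6-[(1S)-3-{[tert-butyl(dimethyl)silyl]oxy}-1-hydroxypropyl]-9,9-diethoxy-3-hydroxy-5,7-dimethyl-2-methylidenenon-4-enoate | CCOC(OCC)C[C@@H](C)[C@H]([C@H](CCO[Si](C)(C)C(C)(C)C)O)/C(C)=C\C(O)C(=C)C(=O)OC | intermediate
11 | methyl (3RS,4Z)-5-[(2S,3S,4R,6RS)-2-(2-{[tert-butyl(dimethyl)silyl]oxy}ethyl)-6-ethoxy-4-methyloxan-3-yl]-3-hydroxy-2-methylidenehex-4-enoate, formed in the flask | CCOC1C[C@@H](C)[C@H]([C@H](CCO[Si](C)(C)C(C)(C)C)O1)/C(C)=C\C(O)C(=C)C(=O)OC | intermediate
12 | methyl (2Z,4Z)-2-(bromomethyl)-5-[(2S,3S,4R,6RS)-2-(2-{[tert-butyl(dimethyl)silyl]oxy}ethyl)-6-ethoxy-4-methyloxan-3-yl]hexa-2,4-dienoate | CCOC1C[C@@H](C)[C@H]([C@H](CCO[Si](C)(C)C(C)(C)C)O1)/C(C)=C\C=C(/CBr)C(=O)OC | intermediate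
13 | methyl (2Z,4Z)-2-(bromomethyl)-5-[(2S,3S,4R,6RS)-6-hydroxy-2-(2-hydroxyethyl)-4-methyloxan-3-yl]hexa-2,4-dienoate (lactol, in equilibrium with the open hydroxy aldehyde), formed in the flask | OC1C[C@@H](C)[C@H]([C@H](CCO)O1)/C(C)=C\C=C(/CBr)C(=O)OC | intermediate
14 | allylindium reagent from 13 (CH2Br replaced by CH2In, monovalent indium), formed in the flask | OC1C[C@@H](C)[C@H]([C@H](CCO)O1)/C(C)=C\C=C(/C[In])C(=O)OC | intermediate
15 | methyl 2-[(1R,2R,4R,5S)-5-[(1S)-1,3-dihydroxypropyl]-2-hydroxy-4,6-dimethylcyclohept-6-en-1-yl]prop-2-enoate, formed in the flask | O[C@@H]1C[C@@H](C)[C@H]([C@H](CCO)O)C(C)=C[C@@H]1C(=C)C(=O)OC | intermediate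
16 | (3aR,6S,7R,8aR)-6-[(1S)-1,3-dihydroxypropyl]-5,7-dimethyl-3-methylidene-3,3a,6,7,8,8a-hexahydro-2H-cyclohepta[b]furan-2-one | C=C1C(=O)O[C@@H]2C[C@@H](C)[C@H]([C@H](CCO)O)C(C)=C[C@H]12 | intermediate
17 | (3S)-3-[(3aR,6S,7R,8aR)-5,7-dimethyl-3-methylidene-2-oxo-3,3a,6,7,8,8a-hexahydro-2H-cyclohepta[b]furan-6-yl]-3-hydroxypropyl acetate | C=C1C(=O)O[C@@H]2C[C@@H](C)[C@H]([C@H](CCOC(C)=O)O)C(C)=C[C@H]12 | intermediate
18 | (3aR,6S,7R,8aR)-6-[(1S)-3-acetoxy-1-{[(2Z)-2-methylbut-2-enoyl]oxy}propyl]-5,7-dimethyl-3-methylidene-3,3a,6,7,8,8a-hexahydro-2H-cyclohepta[b]furan-2-one | C=C1C(=O)O[C@@H]2C[C@@H](C)[C@H]([C@H](CCOC(C)=O)OC(=O)/C(C)=C\C)C(C)=C[C@H]12 | target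

**Totals**
Total step count: 8. Longest linear sequence: 8 steps (1 and 2 to 18).

**Three steps most likely to fail, with fallbacks**

Step 6 (ring closure). The risks are protonation of the allylindium before the slow seven-membered closure, loss of the Z C5=C6 geometry by metal migration along the pentadienyl system, attack through the distal carbon C5 to give a cyclopentanol, and the wrong face relative to C1/C10. Fallback: the transient organoindium is replaced by an isolable boron reagent. Setting out from 12, borylation (B2pin2, Pd2(dba)3 2.5 mol%, DMSO, 50 °C) gives the configurationally stable allylboronate F5. Acid unmasking (1 M HCl, THF) gives the lactol allylboronate F6, which cyclises on warming (toluene, 50 °C) by intramolecular allylboration, strictly at the γ-carbon through a chair transition state. Lactonisation on acidic work-up brings the route back at 16. This does not correct a wrong facial preference, which would need C7/C8 to be set before ring closure.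

Step 2 (conjugate addition–aldol). The weak point is the C1/C10 relationship, which rests on the enolate distinguishing CH3 from CH2CH(OEt)2, and to a lesser extent the enantioselectivity of the copper step. Fallback: the two events are separated and the aldol is put under catalyst control. Setting out from 3, the same copper-catalysed methyl addition is quenched with TMSCl/Et3N to give the trimethylsilyl enol ether F1. A syn-selective Mukaiyama aldol with 4, catalysed by the acyloxyborane from BH3·THF and the matching enantiomer of 2-O-(2,6-diisopropoxybenzoyl)tartaric acid (20 mol%, EtCN, −78 °C), gives the silyl ether F2. K2CO3/MeOH then returns the route at 6.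

Step 4 (reduction–vinylalumination). The aluminium lactolate may not open fast enough for the vinylalane to add, and diol 10 can cyclodehydrate on acidic silica (use it crude or on buffered silica). Fallback: a stepwise aldol–elimination replaces the vinylmetal addition. Setting out from 8, iBu2AlH reduction is worked up to isolate lactol 9. Addition of the lithium enolate of methyl 3-(dimethylamino)propanoate (LiN(iPr)2, THF, −78 → −20 °C, 3 equiv) gives the amino diol F3. MeI converts it into the ammonium iodide F4, and DBU eliminates trimethylamine to return the route at 10.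

**Further compounds**
F1 | step 2 | (Z)-trimethylsilyl enol ether (C2=C3) of (4R)-6,6-diethoxy-4-methylhexan-2-one | CCOC(OCC)C[C@@H](C)/C=C(/C)O[Si](C)(C)C
F2 | step 2 | trimethylsilyl ether of 6 at the secondary hydroxyl | CCOC(OCC)C[C@@H](C)[C@H]([C@H](CCO[Si](C)(C)C(C)(C)C)O[Si](C)(C)C)C(C)=O
F3 | step 4 | methyl (4Z,6S,7R)-2-[(dimethylamino)methyl]-6-[(1S)-3-{[tert-butyl(dimethyl)silyl]oxy}-1-hydroxypropyl]-9,9-diethoxy-3-hydroxy-5,7-dimethylnon-4-enoate | CCOC(OCC)C[C@@H](C)[C@H]([C@H](CCO[Si](C)(C)C(C)(C)C)O)/C(C)=C\C(O)C(CN(C)C)C(=O)OC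
F4 | step 4 | N-methyl ammonium iodide of F3 | CCOC(OCC)C[C@@H](C)[C@H]([C@H](CCO[Si](C)(C)C(C)(C)C)O)/C(C)=C\C(O)C(C[N+](C)(C)C)C(=O)OC.[I-]
F5 | step 6 | pinacol allylboronate corresponding to 12 (CH2Br replaced by CH2Bpin) | CCOC1C[C@@H](C)[C@H]([C@H](CCO[Si](C)(C)C(C)(C)C)O1)/C(C)=C\C=C(/CB2OC(C)(C)C(C)(C)O2)C(=O)OC
F6 | step 6 | pinacol allylboronate lactol corresponding to 13 | OC1C[C@@H](C)[C@H]([C@H](CCO)O1)/C(C)=C\C=C(/CB2OC(C)(C)C(C)(C)O2)C(=O)OC
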